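**Retrosynthetic overview**
- The target is a (2R)-flavanone (rings D, E, F) whose ring D carbon C6 is bonded to C4 of a (2S,4S)-2,4-trans flavan (rings A, B, C). The flavanone is built last on the pendant aryl ring D, by oxa-Michael closure of a chalcone made from an ortho-acetyl phenol.
- Key disconnection: the flavan C2–phenyl bond, made from a C2 radical (from an N-hydroxyphthalimide ester) and iodobenzene at nickel. The strategy rests on flavan C2 being bonded to the ring oxygen O1 and lying 1,3 to C4 in pyran ring C, where the C4 aryl group is held pseudoaxial by the peri 5-OMe of ring A and blocks one face of C2.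
- C4–aryl bond: Friedel–Crafts alkylation of silylated 3,5-dimethoxyphenol by a C4 benzylic cation, trans to the C2 carboxyl group, which is later exchanged for phenyl.
- Pyran ring C (first ring formed): intramolecular Friedel–Crafts acylation of an (S)-aryloxysuccinic acid. C2 comes from dimethyl (R)-malate by Mitsunobu inversion; the ring A phenol comes from 2,6-dibromo-4-methoxyphenol.
- Ring order: ring C (step 7), then pyranone ring F (step 18).

Key step: step 12

Remark: 2,6-dibromo-4-methoxyphenol (one bromination from 4-methoxyphenol) is taken as commercial. The carbinol centres formed in steps 8 and 15 are destroyed in steps 10 and 16, so the major epimer is drawn for 13 and none is specified for 24. In step 18 the cinchona pseudoenantiomer is the one whose sense of induction gives 2R.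

**Step 1**
Reactants: 1 2,6-dibromo-4-methoxyphenol
Product: 2 1,3-dibromo-2,5-dimethoxybenzene
Conditions: MeI, K2CO3, DMF, rt
Reagents that add atoms: iodomethane, CI
Why: Williamson O-methylation of an acidic, if hindered, 2,6-dibromophenol should be clean and gives a symmetric dibromide with the central and para methoxy groups of ring A in place.

**Step 2**
Reactants: 2 1,3-dibromo-2,5-dimethoxybenzene
Product: 5 3-bromo-2,5-dimethoxyphenol, via aryllithium 3 (not isolated), via lithium aryltrimethoxyborate 4 (not isolated)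
Conditions: n-BuLi (1.05 equiv), THF, −78 °C; B(OMe)3; then AcOH, 30% H2O2, 0 °C → rt
Reagents that add atoms: hydrogen peroxide, OO
Why: Bromine–lithium exchange at one of two equivalent C–Br bonds, borylation and boronate oxidation should turn one bromide into a phenol without any statistical protection.

**Step 3**
Reactants: 5 3-bromo-2,5-dimethoxyphenol
Product: 6 1-(benzyloxy)-3-bromo-2,5-dimethoxybenzene
Conditions: BnBr, K2CO3, DMF, rt
Reagents that add atoms: benzyl bromide, BrCc1ccccc1
Why: Williamson benzylation installs the ether that masks the later flavan 7-OH and survives base, hydride, fluoride and cathodic conditions.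

**Step 4**
Reactants: 6 1-(benzyloxy)-3-bromo-2,5-dimethoxybenzene
Product: 7 3-(benzyloxy)-2,5-dimethoxyphenol
Conditions: Pd2(dba)3 (2 mol%), t-BuXPhos (8 mol%), KOH, 1,4-dioxane/H2O, 100 °C; then aq. HCl
Reagents that add atoms: potassium hydroxide, [K+].[OH-]
Why: Palladium-catalysed hydroxylation of an aryl bromide with KOH (Buchwald-type C–O coupling) is established for electron-rich ortho-substituted bromides and leaves benzyl and methyl ethers alone.

**Step 5**
Reactants: 7 3-(benzyloxy)-2,5-dimethoxyphenol; 8 dimethyl (R)-malate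
Product: 9 dimethyl (S)-2-[3-(benzyloxy)-2,5-dimethoxyphenoxy]succinate
Conditions: PPh3, DIAD, toluene, 0 °C → rt
Reagents that add atoms: none
Why: Mitsunobu etherification of the phenol with the secondary α-hydroxy ester goes by SN2 with inversion, so the (R)-alcohol should give the (S)-aryl ether that becomes chroman C2.

**Step 6**
Reactants: 9 dimethyl (S)-2-[3-(benzyloxy)-2,5-dimethoxyphenoxy]succinate
Product: 10 (S)-2-[3-(benzyloxy)-2,5-dimethoxyphenoxy]succinic acid
Conditions: LiOH, THF/H2O, 0 °C; then aq. HCl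
Reagents that add atoms: lithium hydroxide, [Li+].[OH-]
Why: Saponification at 0 °C should outrun β-elimination of the aryloxide and α-epimerisation, since the carboxylates formed no longer enolise readily.

**Step 7**
Reactants: 10 (S)-2-[3-(benzyloxy)-2,5-dimethoxyphenoxy]succinic acid
Product: 12 (S)-7-(benzyloxy)-5,8-dimethoxy-4-oxochromane-2-carboxylic acid, via aryloxysuccinic anhydride 11 (not isolated)
Conditions: TFAA (3 equiv), CH2Cl2, 0 °C → rt; then H2O
Reagents that add atoms: none
Why: TFAA dehydrates the diacid to the cyclic anhydride, whose CH2-bound carbonyl acylates the only free carbon ortho to the aryloxy oxygen (activated by three alkoxy groups) in a six-membered intramolecular Friedel–Crafts acylation that closes ring C and leaves C2 untouched.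

**Step 8**
Reactants: 12 (S)-7-(benzyloxy)-5,8-dimethoxy-4-oxochromane-2-carboxylic acid
Product: 13 (2S,4S)-7-(benzyloxy)-4-hydroxy-5,8-dimethoxychromane-2-carboxylic acid
Conditions: NaBH4, THF/MeOH, 0 °C; then aq. citric acid
Reagents that add atoms: none
Why: Borohydride reduces the aryl ketone while the carboxylate is inert; the carbinol centre (mainly 2,4-cis, as in flavanone reductions) does not matter because C4 is ionised in step 10.

**Step 9**
Reactants: 14 3,5-dimethoxyphenol
Product: 15 (3,5-dimethoxyphenoxy)triisopropylsilane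
Conditions: TIPSCl, imidazole, DMF, rt
Reagents that add atoms: chlorotriisopropylsilane, CC(C)[Si](Cl)(C(C)C)C(C)C
Why: Silylation of the phenol gives a phloroglucinol-type nucleophile whose two carbons next to oxygen are shielded by the bulky silyl group, leaving the carbon between the methoxy groups as the open site.

**Step 10**
Reactants: 13 (2S,4S)-7-(benzyloxy)-4-hydroxy-5,8-dimethoxychromane-2-carboxylic acid; 15 (3,5-dimethoxyphenoxy)triisopropylsilane
Product: 17 (2S,4S)-7-(benzyloxy)-4-[2,6-dimethoxy-4-(triisopropylsilyloxy)phenyl]-5,8-dimethoxychromane-2-carboxylic acid, via chroman-4-yl cation 16 (not isolated)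
Conditions: 15 (3 equiv), BF3·OEt2 (1.5 equiv), CH2Cl2, −40 → 0 °C
Reagents that add atoms: none
Why: BF3 ionises the benzylic alcohol to a C4 cation stabilised by O1, 5-OMe and 7-OBn, and Friedel–Crafts alkylation at the arene carbon para to the silyloxy group takes place pseudoaxially on the face opposite the pseudoequatorial C2 carboxyl group, giving the 2,4-trans (4S) acid under substrate control (also the thermodynamic isomer); the minor cis acid is removed here, because after step 12 it would end as the enantiomer.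

**Step 11**
Reactants: 17 (2S,4S)-7-(benzyloxy)-4-[2,6-dimethoxy-4-(triisopropylsilyloxy)phenyl]-5,8-dimethoxychromane-2-carboxylic acid
Product: 18 1,3-dioxoisoindolin-2-yl (2S,4S)-7-(benzyloxy)-4-[2,6-dimethoxy-4-(triisopropylsilyloxy)phenyl]-5,8-dimethoxychromane-2-carboxylate
Conditions: N-hydroxyphthalimide, DIC, DMAP (cat.), CH2Cl2, rt
Reagents that add atoms: N-hydroxyphthalimide, ON1C(=O)c2ccccc2C1=O
Why: Carbodiimide (Steglich-type) esterification gives the redox-active ester under neutral conditions that spare the silyl and benzyl ethers.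

**Step 12**
Reactants: 18 1,3-dioxoisoindolin-2-yl (2S,4S)-7-(benzyloxy)-4-[2,6-dimethoxy-4-(triisopropylsilyloxy)phenyl]-5,8-dimethoxychromane-2-carboxylate; 19 iodobenzene
Product: 21 (2S,4S)-7-(benzyloxy)-4-[2,6-dimethoxy-4-(triisopropylsilyloxy)phenyl]-5,8-dimethoxy-2-phenylchromane, via flavan C2 radical 20 (not isolated)
Conditions: NiCl2(dme) (20 mol%), 2,2'-bipyridine (24 mol%), AgNO3 (0.3 equiv), 19 (3 equiv), LiCl, NMP, Mg anode, carbon cathode, undivided cell, constant current, rt
Reagents that add atoms: none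
Why: Cathodic reduction turns divalent nickel into low-valent Ni(bpy), which adds iodobenzene to give a phenylnickel species, while single-electron reduction of the N-hydroxyphthalimide ester releases phthalimide anion, CO2 and the O1-stabilised secondary radical 20 at C2; the radical is trapped at nickel and reductive elimination from trivalent nickel forms the C2–phenyl bond. The closest known reaction type is the nickel-electrocatalytic, silver-assisted decarboxylative arylation of redox-active esters, α-oxygenated acids included, with aryl iodides. No ring is closed. The new C2 stereocentre is set by substrate control: the C4 aryl group, held pseudoaxial by the peri 5-OMe, lies 1,3 to C2 and shields one face of the planar radical, so nickel and then phenyl arrive anti to it and the 2,4-trans (2S) flavan should result, which is also the more stable epimer (aryl axial, phenyl equatorial). The step needs facial selectivity at C2 and chemoselectivity for radical capture over reduction to the 2-unsubstituted chroman; the first is secured by the C4 aryl group, the second by the excess of iodobenzene and the current-limited generation of the radical. Because both C2 epimers of the ester give the same radical, only the C4 configuration has to be pure.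

**Step 13**
Reactants: 21 (2S,4S)-7-(benzyloxy)-4-[2,6-dimethoxy-4-(triisopropylsilyloxy)phenyl]-5,8-dimethoxy-2-phenylchromane
Product: 22 4-[(2S,4S)-7-(benzyloxy)-5,8-dimethoxy-2-phenylchroman-4-yl]-3,5-dimethoxyphenol
Conditions: TBAF, THF, 0 °C; then aq. NH4Cl
Reagents that add atoms: none
Why: Fluoride cleaves the aryl silyl ether selectively and leaves the benzyl ether, the methyl ethers and both stereocentres untouched.

**Step 14**
Reactants: 22 4-[(2S,4S)-7-(benzyloxy)-5,8-dimethoxy-2-phenylchroman-4-yl]-3,5-dimethoxyphenol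
Product: 23 3-[(2S,4S)-7-(benzyloxy)-5,8-dimethoxy-2-phenylchroman-4-yl]-6-hydroxy-2,4-dimethoxybenzaldehyde
Conditions: MgCl2, Et3N, (CH2O)n, THF, reflux; then aq. NH4Cl
Reagents that add atoms: paraformaldehyde (as formaldehyde), C=O
Why: Casnati–Skattebøl ortho-formylation goes through the magnesium phenoxide, so only the free phenol ring D can react (its two ortho carbons are equivalent, the para carbon is blocked), and the basic medium avoids the acid that could cleave the C4–aryl bond by retro-Friedel–Crafts reaction.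

**Step 15**
Reactants: 23 3-[(2S,4S)-7-(benzyloxy)-5,8-dimethoxy-2-phenylchroman-4-yl]-6-hydroxy-2,4-dimethoxybenzaldehyde
Product: 24 4-[(2S,4S)-7-(benzyloxy)-5,8-dimethoxy-2-phenylchroman-4-yl]-2-(1-hydroxyethyl)-3,5-dimethoxyphenol
Conditions: MeMgBr (3.5 equiv), THF, −78 → 0 °C; then aq. NH4Cl
Reagents that add atoms: methylmagnesium bromide, C[Mg]Br
Why: Grignard addition to the aldehyde (after deprotonation of the phenol) gives the carbinol as an epimer mixture that is oxidised in the next step.

**Step 16**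
Reactants: 24 4-[(2S,4S)-7-(benzyloxy)-5,8-dimethoxy-2-phenylchroman-4-yl]-2-(1-hydroxyethyl)-3,5-dimethoxyphenol
Product: 25 1-{3-[(2S,4S)-7-(benzyloxy)-5,8-dimethoxy-2-phenylchroman-4-yl]-6-hydroxy-2,4-dimethoxyphenyl}ethan-1-one
Conditions: MnO2 (excess), CH2Cl2, rt
Reagents that add atoms: none
Why: MnO2 oxidises the benzylic alcohol to the ortho-hydroxy acetophenone under neutral conditions and tolerates the free phenol and the benzyl ether.

**Step 17**
Reactants: 25 1-{3-[(2S,4S)-7-(benzyloxy)-5,8-dimethoxy-2-phenylchroman-4-yl]-6-hydroxy-2,4-dimethoxyphenyl}ethan-1-one; 26 benzaldehyde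
Product: 27 (E)-1-{3-[(2S,4S)-7-(benzyloxy)-5,8-dimethoxy-2-phenylchroman-4-yl]-6-hydroxy-2,4-dimethoxyphenyl}-3-phenylprop-2-en-1-one
Conditions: KOH, EtOH, rt; then AcOH, 0 °C
Reagents that add atoms: none
Why: Claisen–Schmidt condensation of the methyl ketone with the non-enolisable aldehyde should give the E chalcone, which stays open as its phenoxide until the cold acidic quench.

**Step 18**
Reactants: 27 (E)-1-{3-[(2S,4S)-7-(benzyloxy)-5,8-dimethoxy-2-phenylchroman-4-yl]-6-hydroxy-2,4-dimethoxyphenyl}-3-phenylprop-2-en-1-one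
Product: 28 (2R)-6-[(2S,4S)-7-(benzyloxy)-5,8-dimethoxy-2-phenylchroman-4-yl]-5,7-dimethoxy-2-phenylchroman-4-one
Conditions: quinine- or quinidine-derived 9-amino-9-deoxy-epi-cinchona thiourea [aryl = 3,5-(CF3)2C6H3] (20 mol%, pseudoenantiomer giving 2R), toluene, rt → 40 °C
Reagents that add atoms: none
Why: Intramolecular oxa-Michael addition (6-endo-trig) of the phenol to the enone closes ring F, with the quinuclidine activating the phenol and the thiourea binding the carbonyl, so the catalyst selects the face of the β-carbon and sets C2 as R, the flavan stereocentres being too remote to interfere.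

**Step 19**
Reactants: 28 (2R)-6-[(2S,4S)-7-(benzyloxy)-5,8-dimethoxy-2-phenylchroman-4-yl]-5,7-dimethoxy-2-phenylchroman-4-one
Product: 29 (2R)-6-[(2S,4S)-7-hydroxy-5,8-dimethoxy-2-phenylchroman-4-yl]-5,7-dimethoxy-2-phenylchroman-4-one
Conditions: H2 (1 atm), 10% Pd/C, EtOAc, rt
Reagents that add atoms: none
Why: Hydrogenolysis of the aryl benzyl ether is faster than cleavage of the cyclic benzylic ethers or reduction of the electron-rich aryl ketone, and the neutral medium cannot open the flavanone.

**Step 20**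
Reactants: 29 (2R)-6-[(2S,4S)-7-hydroxy-5,8-dimethoxy-2-phenylchroman-4-yl]-5,7-dimethoxy-2-phenylchroman-4-one
Product: 30 (2R)-5-hydroxy-6-[(2S,4S)-7-hydroxy-5,8-dimethoxy-2-phenylchroman-4-yl]-7-methoxy-2-phenylchroman-4-one
Conditions: BCl3 (4 equiv), CH2Cl2, −78 → 0 °C; then MeOH, H2O
Reagents that add atoms: none
Why: BCl3 chelates between the C4 carbonyl and the peri 5-OMe of the flavanone and cleaves only that methyl ether (chelation-controlled demethylation), while the other methyl ethers stay and the base-free medium keeps the flavanone C2 centre.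

**Compound list**
1 | 2,6-dibromo-4-methoxyphenol | COc1cc(Br)c(O)c(Br)c1 | starting material
2 | 1,3-dibromo-2,5-dimethoxybenzene | COc1cc(Br)c(OC)c(Br)c1 | intermediate
3 | (3-bromo-2,5-dimethoxyphenyl)lithium | [Li]c1cc(OC)cc(Br)c1OC | intermediate
4 | lithium (3-bromo-2,5-dimethoxyphenyl)trimethoxyborate | [Li+].CO[B-](OC)(OC)c1cc(OC)cc(Br)c1OC | intermediate
5 | 3-bromo-2,5-dimethoxyphenol | COc1cc(O)c(OC)c(Br)c1 | intermediate
6 | 1-(benzyloxy)-3-bromo-2,5-dimethoxybenzene | COc1cc(Br)c(OC)c(OCc2ccccc2)c1 | intermediate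
7 | 3-(benzyloxy)-2,5-dimethoxyphenol | COc1cc(O)c(OC)c(OCc2ccccc2)c1 | intermediate
8 | dimethyl (R)-malate | COC(=O)C[C@@H](O)C(=O)OC | starting material
9 | dimethyl (S)-2-[3-(benzyloxy)-2,5-dimethoxyphenoxy]succinate | COC(=O)C[C@H](Oc1cc(OC)cc(OCc2ccccc2)c1OC)C(=O)OC | intermediate
10 | (S)-2-[3-(benzyloxy)-2,5-dimethoxyphenoxy]succinic acid | OC(=O)C[C@H](Oc1cc(OC)cc(OCc2ccccc2)c1OC)C(=O)O | intermediate
11 | (S)-3-[3-(benzyloxy)-2,5-dimethoxyphenoxy]dihydrofuran-2,5-dione | O=C1C[C@H](Oc2cc(OC)cc(OCc3ccccc3)c2OC)C(=O)O1 | intermediate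
12 | (S)-7-(benzyloxy)-5,8-dimethoxy-4-oxochromane-2-carboxylic acid | O=C1C[C@@H](C(=O)O)Oc2c(OC)c(OCc3ccccc3)cc(OC)c12 | intermediate
13 | (2S,4S)-7-(benzyloxy)-4-hydroxy-5,8-dimethoxychromane-2-carboxylic acid (2,4-cis, major epimer) | O[C@H]1C[C@@H](C(=O)O)Oc2c(OC)c(OCc3ccccc3)cc(OC)c21 | intermediate
14 | 3,5-dimethoxyphenol | COc1cc(O)cc(OC)c1 | starting material
15 | (3,5-dimethoxyphenoxy)triisopropylsilane | COc1cc(OC)cc(O[Si](C(C)C)(C(C)C)C(C)C)c1 | intermediate
16 | (2S)-7-(benzyloxy)-2-carboxy-5,8-dimethoxychroman-4-ylium | OC(=O)[C@@H]1C[CH+]c2c(OC)cc(OCc3ccccc3)c(OC)c2O1 | intermediate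
17 | (2S,4S)-7-(benzyloxy)-4-[2,6-dimethoxy-4-(triisopropylsilyloxy)phenyl]-5,8-dimethoxychromane-2-carboxylic acid (2,4-trans) | COc1cc(O[Si](C(C)C)(C(C)C)C(C)C)cc(OC)c1[C@@H]1C[C@@H](C(=O)O)Oc2c(OC)c(OCc3ccccc3)cc(OC)c21 | intermediate
18 | 1,3-dioxoisoindolin-2-yl (2S,4S)-7-(benzyloxy)-4-[2,6-dimethoxy-4-(triisopropylsilyloxy)phenyl]-5,8-dimethoxychromane-2-carboxylate (2,4-trans) | COc1cc(O[Si](C(C)C)(C(C)C)C(C)C)cc(OC)c1[C@@H]1C[C@@H](C(=O)ON2C(=O)c3ccccc3C2=O)Oc2c(OC)c(OCc3ccccc3)cc(OC)c21 | intermediate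
19 | iodobenzene | Ic1ccccc1 | starting material
20 | (4S)-7-(benzyloxy)-4-[2,6-dimethoxy-4-(triisopropylsilyloxy)phenyl]-5,8-dimethoxychroman-2-yl radical | COc1cc(O[Si](C(C)C)(C(C)C)C(C)C)cc(OC)c1[C@@H]1C[CH]Oc2c(OC)c(OCc3ccccc3)cc(OC)c21 | intermediate
21 | (2S,4S)-7-(benzyloxy)-4-[2,6-dimethoxy-4-(triisopropylsilyloxy)phenyl]-5,8-dimethoxy-2-phenylchromane (2,4-trans) | COc1cc(O[Si](C(C)C)(C(C)C)C(C)C)cc(OC)c1[C@@H]1C[C@@H](c2ccccc2)Oc2c(OC)c(OCc3ccccc3)cc(OC)c21 | intermediate
22 | 4-[(2S,4S)-7-(benzyloxy)-5,8-dimethoxy-2-phenylchroman-4-yl]-3,5-dimethoxyphenol | COc1cc(O)cc(OC)c1[C@@H]1C[C@@H](c2ccccc2)Oc2c(OC)c(OCc3ccccc3)cc(OC)c21 | intermediate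
23 | 3-[(2S,4S)-7-(benzyloxy)-5,8-dimethoxy-2-phenylchroman-4-yl]-6-hydroxy-2,4-dimethoxybenzaldehyde | COc1cc(O)c(C=O)c(OC)c1[C@@H]1C[C@@H](c2ccccc2)Oc2c(OC)c(OCc3ccccc3)cc(OC)c21 | intermediate
24 | 4-[(2S,4S)-7-(benzyloxy)-5,8-dimethoxy-2-phenylchroman-4-yl]-2-(1-hydroxyethyl)-3,5-dimethoxyphenol (carbinol epimers) | COc1cc(O)c(C(C)O)c(OC)c1[C@@H]1C[C@@H](c2ccccc2)Oc2c(OC)c(OCc3ccccc3)cc(OC)c21 | intermediate
25 | 1-{3-[(2S,4S)-7-(benzyloxy)-5,8-dimethoxy-2-phenylchroman-4-yl]-6-hydroxy-2,4-dimethoxyphenyl}ethan-1-one | COc1cc(O)c(C(C)=O)c(OC)c1[C@@H]1C[C@@H](c2ccccc2)Oc2c(OC)c(OCc3ccccc3)cc(OC)c21 | intermediate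
26 | benzaldehyde | O=Cc1ccccc1 | starting material
27 | (E)-1-{3-[(2S,4S)-7-(benzyloxy)-5,8-dimethoxy-2-phenylchroman-4-yl]-6-hydroxy-2,4-dimethoxyphenyl}-3-phenylprop-2-en-1-one | COc1cc(O)c(C(=O)/C=C/c2ccccc2)c(OC)c1[C@@H]1C[C@@H](c2ccccc2)Oc2c(OC)c(OCc3ccccc3)cc(OC)c21 | intermediate
28 | (2R)-6-[(2S,4S)-7-(benzyloxy)-5,8-dimethoxy-2-phenylchroman-4-yl]-5,7-dimethoxy-2-phenylchroman-4-one | COc1cc2c(c(OC)c1[C@@H]1C[C@@H](c3ccccc3)Oc3c(OC)c(OCc4ccccc4)cc(OC)c31)C(=O)C[C@H](c1ccccc1)O2 | intermediate
29 | (2R)-6-[(2S,4S)-7-hydroxy-5,8-dimethoxy-2-phenylchroman-4-yl]-5,7-dimethoxy-2-phenylchroman-4-one | COc1cc2c(c(OC)c1[C@@H]1C[C@@H](c3ccccc3)Oc3c(OC)c(O)cc(OC)c31)C(=O)C[C@H](c1ccccc1)O2 | intermediate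
30 | (2R)-5-hydroxy-6-[(2S,4S)-7-hydroxy-5,8-dimethoxy-2-phenylchroman-4-yl]-7-methoxy-2-phenylchroman-4-one | COc1cc2c(c(O)c1[C@@H]1C[C@@H](c3ccccc3)Oc3c(OC)c(O)cc(OC)c31)C(=O)C[C@H](c1ccccc1)O2 | target

**Step count**
Total: 20 steps. Longest linear sequence: 19 steps (steps 1–8 and 10–20; step 9 is a one-step side branch).

**Steps most likely to fail**

Step 12. The C2 radical may be reduced or pick up hydrogen before nickel captures it, the activated ester may be lost to hydrolysis, or the facial discrimination at C2 may be weaker than expected. The fallback leaves the radical manifold for a polar one and sets out from acid 17. Oxidative decarboxylation with Pb(OAc)4 (Cu(OAc)2 cat., pyridine, benzene, rt) should give (4S)-7-(benzyloxy)-4-[2,6-dimethoxy-4-(triisopropylsilyloxy)phenyl]-5,8-dimethoxychroman-2-yl acetate F1 as an anomer mixture. Ionisation of F1 with BF3·OEt2 in the presence of PhBF3K (MeCN/CH2Cl2, −20 → 0 °C) should transfer phenyl to the cyclic oxocarbenium ion anti to the C4 aryl group, as in the known coupling of acetals with organotrifluoroborates. This returns to the route at 21.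

Step 10. The cation may attack the arene carbon next to the silyloxy group instead of the one between the methoxy groups, the trans selectivity may be incomplete, ring A of a second molecule may compete as nucleophile, or the silyl ether may be lost. The fallback fixes the arene carbon beforehand with a metal and sets out from 13 and 15.
- Electrophile: esterification of 13 with TMSCHN2 (toluene/MeOH) should give methyl (2S,4S)-7-(benzyloxy)-4-hydroxy-5,8-dimethoxychromane-2-carboxylate F4, and acetylation (Ac2O, pyridine, DMAP) the 4-acetate, methyl (2S,4S)-4-acetoxy-7-(benzyloxy)-5,8-dimethoxychromane-2-carboxylate F5.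
- Nucleophile: directed lithiation of 15 (n-BuLi, TMEDA, THF, 0 °C) occurs between the two methoxy groups and gives [2,6-dimethoxy-4-(triisopropylsilyloxy)phenyl]lithium F2, which ZnBr2 converts into [2,6-dimethoxy-4-(triisopropylsilyloxy)phenyl]zinc bromide F3.
- Coupling: F5 and F3 (CH2Cl2/toluene, 0 °C → rt) should couple by zinc-assisted ionisation of the acetate and ipso aryl transfer, the reaction type used for C-aryl glycosides from glycosyl halides and arylzinc reagents. Attack is again trans to the C2 ester and gives methyl (2S,4S)-7-(benzyloxy)-4-[2,6-dimethoxy-4-(triisopropylsilyloxy)phenyl]-5,8-dimethoxychromane-2-carboxylate F6.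
- Return: saponification of F6 (LiOH, THF/H2O) comes back to the route at 17.

Step 18. Ring closure of the unactivated chalcone may be slow, catalyst control over the remote C2 centre may be weak, and retro-oxa-Michael equilibration may erode the epimer ratio. The fallback replaces C–O bond formation by enantioselective C–C bond formation and sets out from acetophenone 25. Condensation with DMF-DMA (toluene, 90 °C) should give (E)-1-{3-[(2S,4S)-7-(benzyloxy)-5,8-dimethoxy-2-phenylchroman-4-yl]-6-hydroxy-2,4-dimethoxyphenyl}-3-(dimethylamino)prop-2-en-1-one F7. HCl in CH2Cl2 at rt closes F7 to 6-[(2S,4S)-7-(benzyloxy)-5,8-dimethoxy-2-phenylchroman-4-yl]-5,7-dimethoxy-4H-chromen-4-one F8. Conjugate addition of PhB(OH)2 to F8 with Pd(OCOCF3)2 (5 mol%), (S)-t-BuPyOx (6 mol%), NH4PF6 and H2O in ClCH2CH2Cl at 60 °C should set C2 under ligand control and comes back to the route at 28.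

**Further compounds**
F1 | step 12 | (4S)-7-(benzyloxy)-4-[2,6-dimethoxy-4-(triisopropylsilyloxy)phenyl]-5,8-dimethoxychroman-2-yl acetate (C2 anomers) | COc1cc(O[Si](C(C)C)(C(C)C)C(C)C)cc(OC)c1[C@@H]1CC(OC(C)=O)Oc2c(OC)c(OCc3ccccc3)cc(OC)c21
F2 | step 10 | [2,6-dimethoxy-4-(triisopropylsilyloxy)phenyl]lithium | [Li]c1c(OC)cc(O[Si](C(C)C)(C(C)C)C(C)C)cc1OC
F3 | step 10 | [2,6-dimethoxy-4-(triisopropylsilyloxy)phenyl]zinc bromide | Br[Zn]c1c(OC)cc(O[Si](C(C)C)(C(C)C)C(C)C)cc1OC
F4 | step 10 | methyl (2S,4S)-7-(benzyloxy)-4-hydroxy-5,8-dimethoxychromane-2-carboxylate | O[C@H]1C[C@@H](C(=O)OC)Oc2c(OC)c(OCc3ccccc3)cc(OC)c21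
F5 | step 10 | methyl (2S,4S)-4-acetoxy-7-(benzyloxy)-5,8-dimethoxychromane-2-carboxylate | CC(=O)O[C@H]1C[C@@H](C(=O)OC)Oc2c(OC)c(OCc3ccccc3)cc(OC)c21
F6 | step 10 | methyl (2S,4S)-7-(benzyloxy)-4-[2,6-dimethoxy-4-(triisopropylsilyloxy)phenyl]-5,8-dimethoxychromane-2-carboxylate | COc1cc(O[Si](C(C)C)(C(C)C)C(C)C)cc(OC)c1[C@@H]1C[C@@H](C(=O)OC)Oc2c(OC)c(OCc3ccccc3)cc(OC)c21
F7 | step 18 | (E)-1-{3-[(2S,4S)-7-(benzyloxy)-5,8-dimethoxy-2-phenylchroman-4-yl]-6-hydroxy-2,4-dimethoxyphenyl}-3-(dimethylamino)prop-2-en-1-one | COc1cc(O)c(C(=O)/C=C/N(C)C)c(OC)c1[C@@H]1C[C@@H](c2ccccc2)Oc2c(OC)c(OCc3ccccc3)cc(OC)c21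
F8 | step 18 | 6-[(2S,4S)-7-(benzyloxy)-5,8-dimethoxy-2-phenylchroman-4-yl]-5,7-dimethoxy-4H-chromen-4-one | COc1cc2occc(=O)c2c(OC)c1[C@@H]1C[C@@H](c2ccccc2)Oc2c(OC)c(OCc3ccccc3)cc(OC)c21
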